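**Plan**

1. Locants are those of the azulene core of the target: C3 carbinol, C3a ring-fusion CH, C4 ester carbon, C5=C6 alkene, C8 CH2, C8a quaternary carbon. The retrosynthesis cuts the C4–O acyl bond (Mitsunobu) and the C3–isopropyl bond (organocerium). The allylic unit O–C4–C5=C6(CH3) is then traced back through the 4-ketone to a cyclohepta-1,4-diene with a silyl enol ether at C3a=C4 and an enoate at C6=C7; the ester is the masked 6-methyl group.
2. Enabling feature: in the seven-membered ring the oxygenated C4 and the methyl-bearing C6 are joined through the single carbon C5. C4–C5–C6 can therefore be drawn as a cyclopropane carrying the cyclopentene C3a=C8a on C4 and a vinyl group C7=C8 on C6. This cis-divinylcyclopropane is cut by a retro-Cope; forward, the 3,3-shift forms C8–C8a and breaks the extra bond C4–C6.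
3. Forward order: ring A (cyclopentene, from 3-methylcyclopentenone) is made first, then the 2-siloxydiene, then the temporary cyclopropane by asymmetric vinylcarbene transfer. Ring B (seven-membered) arises in the Cope step. The ester is then reduced to the methyl group, the alkene moved to C5=C6, the C4 ketone reduced, the C3 ketone unmasked, the isopropyl group added and the anisate installed.
4. Stereochemistry: the cyclopropane is set by the chiral dirhodium catalyst and its configuration is transferred to C8a in the Cope step. C3a is set by equilibration to the trans ring fusion. C4 is set by hydride attack anti to the angular methyl, then Mitsunobu inversion. C3 is set by isopropyl addition anti to the C3a–C4 bond.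

Key step: step 7

Assumption: Rh2(S-DOSP)4 is taken to give the (1S,2R)-cyclopropane by analogy with its established sense of induction for terminal alkenes; the enantiomeric catalyst is equally available should the sense be opposite.

**Route**

Step 1
Reactants: 1 3-methylcyclopent-2-en-1-one
Product: 3 2-bromo-3-methylcyclopent-2-en-1-one, via trans-2,3-dibromo-3-methylcyclopentan-1-one 2 (not isolated)
Conditions: Br2, CH2Cl2, 0 °C; then Et3N, 0 °C → rt
Reagents that add atoms: bromine, BrBr
Why: Bromination–dehydrobromination: anti addition of bromine to the enone, then base-induced loss of HBr from the dibromide, should give the 2-bromoenone, which has no stereocentre.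

Step 2
Reactants: 3 2-bromo-3-methylcyclopent-2-en-1-one
Product: 4 6-bromo-7-methyl-1,4-dioxaspiro[4.4]non-6-ene
Conditions: HOCH2CH2OH, p-TsOH·H2O (cat.), benzene, reflux (Dean–Stark)
Reagents that add atoms: ethylene glycol, OCCO
Why: Acid-catalysed ketalisation with azeotropic removal of water is the standard preparation of 2-bromoenone ketals as masked α-keto vinyl anions, and the bromine keeps the double bond in place.

Step 3
Reactants: 4 6-bromo-7-methyl-1,4-dioxaspiro[4.4]non-6-ene; 5 N-methoxy-N-methylacetamide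
Product: 7 1-(7-methyl-1,4-dioxaspiro[4.4]non-6-en-6-yl)ethan-1-one, via vinyllithium 6 (not isolated)
Conditions: n-BuLi, THF, −78 °C; then 5, −78 → 0 °C; aq. NH4Cl
Reagents that add atoms: none
Why: Bromine–lithium exchange gives the vinyllithium, and its acylation by the N-methoxy-N-methyl amide stops at the ketone because the chelated tetrahedral adduct survives until work-up.

Step 4
Reactants: 7 1-(7-methyl-1,4-dioxaspiro[4.4]non-6-en-6-yl)ethan-1-one
Product: 9 tert-butyl(dimethyl){[1-(7-methyl-1,4-dioxaspiro[4.4]non-6-en-6-yl)ethenyl]oxy}silane, via lithium enolate 8 (not isolated)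
Conditions: lithium diisopropylamide, THF, −78 °C; then TBSCl, HMPA, −78 → 0 °C
Reagents that add atoms: tert-butyldimethylsilyl chloride, CC(C)(C)[Si](C)(C)Cl
Why: Kinetic deprotonation of the enone at the acetyl methyl group and O-silylation of the enolate should give the cross-conjugated 2-siloxydiene without touching the ketal.

Step 5
Reactants: 10 methyl but-3-enoate
Product: 11 methyl 2-diazobut-3-enoate
Conditions: p-ABSA, DBU, MeCN, 0 °C (used at once as a cold solution)
Reagents that add atoms: 4-acetamidobenzenesulfonyl azide, CC(=O)Nc1ccc(cc1)S(=O)(=O)N=[N+]=[N-]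
Why: Regitz diazo transfer to the α-position of the β,γ-unsaturated ester (through its dienolate) is the direct route to vinyldiazoacetates.

Step 6
Reactants: 9 tert-butyl(dimethyl){[1-(7-methyl-1,4-dioxaspiro[4.4]non-6-en-6-yl)ethenyl]oxy}silane; 11 methyl 2-diazobut-3-enoate
Product: 12 methyl (1S,2R)-2-[(tert-butyldimethylsilyl)oxy]-1-ethenyl-2-(7-methyl-1,4-dioxaspiro[4.4]non-6-en-6-yl)cyclopropane-1-carboxylate
Conditions: Rh2(S-DOSP)4 (dirhodium tetrakis[(S)-N-(4-dodecylbenzenesulfonyl)prolinate], 1 mol %), 11 added slowly, hexanes, −45 °C → rt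
Reagents that add atoms: none
Why: Dirhodium-catalysed cyclopropanation by the donor/acceptor vinylcarbene should take place at the electron-rich, unhindered CH2=C(OSi) bond and not at the tetrasubstituted ring alkene; the vinyl group ends cis to the ring-alkenyl substituent, and the prolinate ligands choose the carbene face and with it both new stereocentres.

Step 7
Reactants: 12 methyl (1S,2R)-2-[(tert-butyldimethylsilyl)oxy]-1-ethenyl-2-(7-methyl-1,4-dioxaspiro[4.4]non-6-en-6-yl)cyclopropane-1-carboxylate
Product: 13 methyl (8aR)-4-[(tert-butyldimethylsilyl)oxy]-8a-methyl-1,2,8,8a-tetrahydro-5H-spiro[azulene-3,2'-[1,3]dioxolane]-6-carboxylate (double bonds C3a=C4 and C6=C7)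
Conditions: toluene (degassed, trace BHT), 120 °C, sealed tube
Reagents that add atoms: none
Why: On heating, the cis-1,2-dialkenylcyclopropane should undergo a concerted 3,3-sigmatropic (Cope) shift through the boat transition state in which the vinyl group and the cyclopentene both lie over the three-membered ring: the alkene termini C8 and C8a bond while the cyclopropane bond C4–C6, which is not part of the target, breaks. The closest known reaction type is the divinylcyclopropane–cycloheptadiene rearrangement that follows rhodium vinylcarbene transfer to 1,3-dienes, including dienes whose reacting terminus bears an inward alkyl group and which rearrange only on heating. The single ring closed is the seven-membered ring, by pericyclic ring enlargement of the cyclopropane (C8–C8a formed between an sp2 CH2 and a fully substituted sp2 carbon), and the shift leaves the silyl enol ether C3a=C4 and the enoate C6=C7 where the oxygen and the ring alkene are needed. The quaternary stereocentre C8a is set by transfer of chirality from the cyclopropane, since in the boat geometry C8 can reach only one face of the cyclopentene, so the (1S,2R)-cyclopropane should give the 8aR product. The step needs the concerted shift to be faster than heterolysis of the donor–acceptor cyclopropane bond, which would erase the stereochemical information; the cis relationship of the two alkenyl groups, the release of cyclopropane strain and the siloxy/ester substitution on the very bond that breaks favour the shift, and no alkyl C–H is placed for a competing homodienyl hydrogen shift.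

Step 8
Reactants: 13 methyl (8aR)-4-[(tert-butyldimethylsilyl)oxy]-8a-methyl-1,2,8,8a-tetrahydro-5H-spiro[azulene-3,2'-[1,3]dioxolane]-6-carboxylate
Product: 14 [(8aR)-4-[(tert-butyldimethylsilyl)oxy]-8a-methyl-1,2,8,8a-tetrahydro-5H-spiro[azulene-3,2'-[1,3]dioxolan]-6-yl]methanol
Conditions: i-Bu2AlH, CH2Cl2, −78 °C; aq. potassium sodium tartrate
Reagents that add atoms: none
Why: 1,2-Reduction of the α,β-unsaturated ester by the aluminium hydride should give the primary allylic alcohol and leave the silyl enol ether and the ketal untouched.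

Step 9
Reactants: 14 [(8aR)-4-[(tert-butyldimethylsilyl)oxy]-8a-methyl-1,2,8,8a-tetrahydro-5H-spiro[azulene-3,2'-[1,3]dioxolan]-6-yl]methanol
Product: 17 tert-butyl(dimethyl){[(8aS)-8a-methyl-6-methylidene-1,2,6,7,8,8a-hexahydro-5H-spiro[azulene-3,2'-[1,3]dioxolan]-4-yl]oxy}silane, via allyl sulfonylhydrazine 15 (not isolated), via allyl diazene 16 (not isolated)
Conditions: PPh3, DEAD, 2-nitrobenzenesulfonylhydrazine, N-methylmorpholine, −30 °C → rt
Reagents that add atoms: none
Why: Reductive 1,3-transposition of the primary allylic alcohol: Mitsunobu N-alkylation of the sulfonylhydrazine, loss of sulfinic acid and retro-ene loss of N2 from the allyl diazene deliver hydrogen to C7 and leave the carbon of the former ester as the exocyclic methylene on C6 (the descriptor of the unchanged C8a switches to S by priority only).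

Step 10
Reactants: 17 tert-butyl(dimethyl){[(8aS)-8a-methyl-6-methylidene-1,2,6,7,8,8a-hexahydro-5H-spiro[azulene-3,2'-[1,3]dioxolan]-4-yl]oxy}silane
Product: 19 (3aS,8aS)-6,8a-dimethyl-1,2,3a,7,8,8a-hexahydro-4H-spiro[azulene-3,2'-[1,3]dioxolan]-4-one, via exocyclic enone 18 (not isolated)
Conditions: TBAF, AcOH, THF, 0 °C; then DBU, toluene, 40 °C
Reagents that add atoms: none
Why: Fluoride cleaves the silyl enol ether to the ketone; the amidine base should then move the exocyclic double bond into conjugation through the C5 dienolate and equilibrate C3a to the trans ring fusion, in which the bulky ketal carbon is equatorial on the seven-membered ring (thermodynamic control).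

Step 11
Reactants: 19 (3aS,8aS)-6,8a-dimethyl-1,2,3a,7,8,8a-hexahydro-4H-spiro[azulene-3,2'-[1,3]dioxolan]-4-one
Product: 20 (3aS,4R,8aS)-6,8a-dimethyl-1,2,3a,7,8,8a-hexahydro-4H-spiro[azulene-3,2'-[1,3]dioxolan]-4-ol
Conditions: NaBH4, CeCl3·7H2O, MeOH, −78 °C
Reagents that add atoms: none
Why: Luche 1,2-reduction of the enone, in which hydride is expected to attack the carbonyl from the face opposite the axial 8a-methyl group, should give the 4R alcohol (hydroxyl cis to that methyl), the epimer that step 14 inverts.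

Step 12
Reactants: 20 (3aS,4R,8aS)-6,8a-dimethyl-1,2,3a,7,8,8a-hexahydro-4H-spiro[azulene-3,2'-[1,3]dioxolan]-4-ol
Product: 21 (3aS,4R,8aS)-4-hydroxy-6,8a-dimethyl-2,3a,4,7,8,8a-hexahydroazulen-3(1H)-one
Conditions: PPTS, acetone/H2O, rt
Reagents that add atoms: water, O
Why: Mild acid-catalysed hydrolysis of the dioxolane with a buffered pyridinium acid at room temperature should free the ketone without ionising the allylic alcohol or dehydrating the β-hydroxy ketone.

Step 13
Reactants: 21 (3aS,4R,8aS)-4-hydroxy-6,8a-dimethyl-2,3a,4,7,8,8a-hexahydroazulen-3(1H)-one; 22 isopropylmagnesium chloride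
Product: 23 (3R,3aS,4R,8aS)-6,8a-dimethyl-3-(propan-2-yl)-1,2,3,3a,4,7,8,8a-octahydroazulene-3,4-diol
Conditions: 22 (4 equiv), CeCl3 (anhydrous), THF, −78 → −40 °C; aq. NH4Cl
Reagents that add atoms: none
Why: Organocerium addition to the ketone, which suppresses enolisation, reduction and retro-aldol cleavage of the alkoxide, should take place on the face opposite the C3a–C4 bond and the 8a-methyl group, so that the tertiary hydroxyl ends cis to the angular methyl.

Step 14
Reactants: 23 (3R,3aS,4R,8aS)-6,8a-dimethyl-3-(propan-2-yl)-1,2,3,3a,4,7,8,8a-octahydroazulene-3,4-diol; 24 4-methoxybenzoic acid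
Product: 25 (3R,3aS,4S,8aS)-3-hydroxy-6,8a-dimethyl-3-(propan-2-yl)-1,2,3,3a,4,7,8,8a-octahydroazulen-4-yl 4-methoxybenzoate
Conditions: 24, PPh3, DIAD, toluene, 0 °C → rt
Reagents that add atoms: none
Why: Mitsunobu esterification should activate only the secondary allylic hydroxyl (the tertiary one is inert), and the carboxylate displaces it with inversion from the less hindered face to give the 4S ester.

**Compound list**

1 | 3-methylcyclopent-2-en-1-one | CC1=CC(=O)CC1 | starting material
2 | trans-2,3-dibromo-3-methylcyclopentan-1-one (racemic, one enantiomer drawn) | C[C@]1(Br)CCC(=O)[C@@H]1Br | intermediate (not isolated)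
3 | 2-bromo-3-methylcyclopent-2-en-1-one | CC1=C(Br)C(=O)CC1 | intermediate
4 | 6-bromo-7-methyl-1,4-dioxaspiro[4.4]non-6-ene | CC1=C(Br)C2(CC1)OCCO2 | intermediate
5 | N-methoxy-N-methylacetamide | CON(C)C(C)=O | starting material
6 | (7-methyl-1,4-dioxaspiro[4.4]non-6-en-6-yl)lithium | [Li]C1=C(C)CCC12OCCO2 | intermediate (not isolated)
7 | 1-(7-methyl-1,4-dioxaspiro[4.4]non-6-en-6-yl)ethan-1-one | CC(=O)C1=C(C)CCC12OCCO2 | intermediate
8 | lithium 1-(7-methyl-1,4-dioxaspiro[4.4]non-6-en-6-yl)ethen-1-olate | [Li]OC(=C)C1=C(C)CCC12OCCO2 | intermediate (not isolated)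
9 | tert-butyl(dimethyl){[1-(7-methyl-1,4-dioxaspiro[4.4]non-6-en-6-yl)ethenyl]oxy}silane | C=C(O[Si](C)(C)C(C)(C)C)C1=C(C)CCC12OCCO2 | intermediate
10 | methyl but-3-enoate | C=CCC(=O)OC | starting material
11 | methyl 2-diazobut-3-enoate | C=CC(=[N+]=[N-])C(=O)OC | intermediate
12 | methyl (1S,2R)-2-[(tert-butyldimethylsilyl)oxy]-1-ethenyl-2-(7-methyl-1,4-dioxaspiro[4.4]non-6-en-6-yl)cyclopropane-1-carboxylate | COC(=O)[C@]1(C=C)C[C@@]1(O[Si](C)(C)C(C)(C)C)C2=C(C)CCC23OCCO3 | intermediate
13 | methyl (8aR)-4-[(tert-butyldimethylsilyl)oxy]-8a-methyl-1,2,8,8a-tetrahydro-5H-spiro[azulene-3,2'-[1,3]dioxolane]-6-carboxylate | COC(=O)C1=CC[C@@]2(C)CCC3(OCCO3)C2=C(O[Si](C)(C)C(C)(C)C)C1 | intermediate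
14 | [(8aR)-4-[(tert-butyldimethylsilyl)oxy]-8a-methyl-1,2,8,8a-tetrahydro-5H-spiro[azulene-3,2'-[1,3]dioxolan]-6-yl]methanol | OCC1=CC[C@@]2(C)CCC3(OCCO3)C2=C(O[Si](C)(C)C(C)(C)C)C1 | intermediate
15 | N-{[(8aR)-4-[(tert-butyldimethylsilyl)oxy]-8a-methyl-1,2,8,8a-tetrahydro-5H-spiro[azulene-3,2'-[1,3]dioxolan]-6-yl]methyl}-2-nitrobenzenesulfonohydrazide (alkylated on the sulfonyl nitrogen) | NN(CC1=CC[C@@]2(C)CCC3(OCCO3)C2=C(O[Si](C)(C)C(C)(C)C)C1)S(=O)(=O)c1ccccc1[N+](=O)[O-] | intermediate (not isolated)
16 | {[(8aR)-4-[(tert-butyldimethylsilyl)oxy]-8a-methyl-1,2,8,8a-tetrahydro-5H-spiro[azulene-3,2'-[1,3]dioxolan]-6-yl]methyl}diazene | N=NCC1=CC[C@@]2(C)CCC3(OCCO3)C2=C(O[Si](C)(C)C(C)(C)C)C1 | intermediate (not isolated)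
17 | tert-butyl(dimethyl){[(8aS)-8a-methyl-6-methylidene-1,2,6,7,8,8a-hexahydro-5H-spiro[azulene-3,2'-[1,3]dioxolan]-4-yl]oxy}silane | C=C1CC[C@@]2(C)CCC3(OCCO3)C2=C(O[Si](C)(C)C(C)(C)C)C1 | intermediate
18 | (8aS)-8a-methyl-6-methylideneoctahydro-4H-spiro[azulene-3,2'-[1,3]dioxolan]-4-one (both C3a epimers) | C=C1CC[C@@]2(C)CCC3(OCCO3)C2C(=O)C1 | intermediate (not isolated)
19 | (3aS,8aS)-6,8a-dimethyl-1,2,3a,7,8,8a-hexahydro-4H-spiro[azulene-3,2'-[1,3]dioxolan]-4-one | O=C1C=C(C)CC[C@@]2(C)CCC3(OCCO3)[C@H]12 | intermediate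
20 | (3aS,4R,8aS)-6,8a-dimethyl-1,2,3a,7,8,8a-hexahydro-4H-spiro[azulene-3,2'-[1,3]dioxolan]-4-ol | O[C@@H]1C=C(C)CC[C@@]2(C)CCC3(OCCO3)[C@H]12 | intermediate
21 | (3aS,4R,8aS)-4-hydroxy-6,8a-dimethyl-2,3a,4,7,8,8a-hexahydroazulen-3(1H)-one | O[C@@H]1C=C(C)CC[C@@]2(C)CCC(=O)[C@H]12 | intermediate
22 | isopropylmagnesium chloride | CC(C)[Mg]Cl | starting material
23 | (3R,3aS,4R,8aS)-6,8a-dimethyl-3-(propan-2-yl)-1,2,3,3a,4,7,8,8a-octahydroazulene-3,4-diol | O[C@@H]1C=C(C)CC[C@@]2(C)CC[C@@](O)(C(C)C)[C@H]12 | intermediate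
24 | 4-methoxybenzoic acid | COc1ccc(cc1)C(=O)O | starting material
25 | (3R,3aS,4S,8aS)-3-hydroxy-6,8a-dimethyl-3-(propan-2-yl)-1,2,3,3a,4,7,8,8a-octahydroazulen-4-yl 4-methoxybenzoate | COc1ccc(C(=O)O[C@H]2C=C(C)CC[C@@]3(C)CC[C@@](O)(C(C)C)[C@H]23)cc1 | target

**Count and risks**

Total step count: 14. Longest linear sequence: 13 steps (steps 1–4 and 6–14); step 5 is a one-step side branch.

Three steps most likely to fail:

Step 7. What may go wrong: the sigmatropic shift is slowed because the methyl group on the cyclopentene terminus must point into the boat transition state, so that heterolysis of the donor–acceptor cyclopropane bond (loss of configuration, ring-opened keto ester) overtakes it. The fallback sets out from 1 and comes back at 19; it makes the quaternary centre by intermolecular conjugate addition and the seven-membered ring by olefin metathesis. 4-Bromo-2-methylbut-1-ene and Mg give (3-methylbut-3-en-1-yl)magnesium bromide F1. Copper-catalysed asymmetric conjugate addition of F1 to 1 (Cu(OTf)2, chiral N-heterocyclic carbene ligand, Et2O, 0 °C) and trapping of the magnesium enolate with acrolein at −78 °C should give (2S,3S)-2-(1-hydroxyprop-2-en-1-yl)-3-methyl-3-(3-methylbut-3-en-1-yl)cyclopentan-1-one F2; the aldehyde enters trans to the larger chain and the carbinol forms as both epimers. Ring-closing metathesis with the second-generation Hoveyda–Grubbs catalyst (toluene, 80 °C) should give (3aS,8aS)-4-hydroxy-6,8a-dimethyl-2,3a,4,7,8,8a-hexahydroazulen-3(1H)-one F3 as a C4 epimer mixture. Ketalisation (ethylene glycol, HC(OEt)3, PPTS, rt) gives (3aS,8aS)-6,8a-dimethyl-1,2,3a,7,8,8a-hexahydro-4H-spiro[azulene-3,2'-[1,3]dioxolan]-4-ol F4, and MnO2 (CH2Cl2) merges the epimers into enone 19, where the route continues with step 11.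

Step 6. What may go wrong: carbene transfer to the hindered 1,1-disubstituted enol ether proceeds with low enantio- or cis-selectivity. The fallback sets out from 9 and comes back at 14; it takes the absolute configuration from a covalently bound auxiliary in place of the chiral catalyst. But-3-enoic acid and (S)-pantolactone (DCC, DMAP) give (3S)-4,4-dimethyl-2-oxooxolan-3-yl but-3-enoate F5; the antipodal auxiliary is equally available should the sense of induction require it. Diazo transfer as in step 5 gives (3S)-4,4-dimethyl-2-oxooxolan-3-yl 2-diazobut-3-enoate F6. Cyclopropanation of 9 with Rh2(O2CC7H15)4 (hexanes, −45 °C → rt) should give (3S)-4,4-dimethyl-2-oxooxolan-3-yl (1S,2R)-2-[(tert-butyldimethylsilyl)oxy]-1-ethenyl-2-(7-methyl-1,4-dioxaspiro[4.4]non-6-en-6-yl)cyclopropane-1-carboxylate F7, a diastereomer that can be purified before heating. Rearrangement under the conditions of step 7 gives (3S)-4,4-dimethyl-2-oxooxolan-3-yl (8aR)-4-[(tert-butyldimethylsilyl)oxy]-8a-methyl-1,2,8,8a-tetrahydro-5H-spiro[azulene-3,2'-[1,3]dioxolane]-6-carboxylate F8, and LiAlH4 (THF, 0 °C) removes the auxiliary to give 14.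

Step 14. What may go wrong: at the hindered allylic carbinol the oxyphosphonium ion loses a proton (diene formation) or is attacked with allylic transposition instead of direct inversion; the same end point is reached if hydride delivery in step 11 is not face-selective. The fallback sets out from 23 and comes back at 25; it resets C4 by hydroxyl-directed reduction and makes the ester with retention. MnO2 (CH2Cl2) oxidises the allylic alcohol of 23 (or of any C4 epimer mixture) to (3R,3aR,8aS)-3-hydroxy-6,8a-dimethyl-3-(propan-2-yl)-2,3,3a,7,8,8a-hexahydroazulen-4(1H)-one F9. Me4NBH(OAc)3 (MeCN/AcOH, −30 °C) binds the tertiary hydroxyl and should deliver hydride intramolecularly to the carbonyl face on the side of the 8a-methyl group, giving (3R,3aS,4S,8aS)-6,8a-dimethyl-3-(propan-2-yl)-1,2,3,3a,4,7,8,8a-octahydroazulene-3,4-diol F10. Acylation of the secondary hydroxyl with 4-methoxybenzoyl chloride (DMAP, pyridine) gives 25.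

**Further compounds**

F1 | step 7 | (3-methylbut-3-en-1-yl)magnesium bromide | C=C(C)CC[Mg]Br
F2 | step 7 | (2S,3S)-2-(1-hydroxyprop-2-en-1-yl)-3-methyl-3-(3-methylbut-3-en-1-yl)cyclopentan-1-one (carbinol epimers) | C=C(C)CC[C@@]1(C)CCC(=O)[C@@H]1C(O)C=C
F3 | step 7 | (3aS,8aS)-4-hydroxy-6,8a-dimethyl-2,3a,4,7,8,8a-hexahydroazulen-3(1H)-one (C4 epimers) | OC1C=C(C)CC[C@@]2(C)CCC(=O)[C@H]12
F4 | step 7 | (3aS,8aS)-6,8a-dimethyl-1,2,3a,7,8,8a-hexahydro-4H-spiro[azulene-3,2'-[1,3]dioxolan]-4-ol (C4 epimers) | OC1C=C(C)CC[C@@]2(C)CCC3(OCCO3)[C@H]12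
F5 | step 6 | (3S)-4,4-dimethyl-2-oxooxolan-3-yl but-3-enoate | C=CCC(=O)O[C@@H]1C(=O)OCC1(C)C
F6 | step 6 | (3S)-4,4-dimethyl-2-oxooxolan-3-yl 2-diazobut-3-enoate | C=CC(=[N+]=[N-])C(=O)O[C@@H]1C(=O)OCC1(C)C
F7 | step 6 | (3S)-4,4-dimethyl-2-oxooxolan-3-yl (1S,2R)-2-[(tert-butyldimethylsilyl)oxy]-1-ethenyl-2-(7-methyl-1,4-dioxaspiro[4.4]non-6-en-6-yl)cyclopropane-1-carboxylate | O=C(O[C@@H]1C(=O)OCC1(C)C)[C@]2(C=C)C[C@@]2(O[Si](C)(C)C(C)(C)C)C3=C(C)CCC34OCCO4
F8 | step 6 | (3S)-4,4-dimethyl-2-oxooxolan-3-yl (8aR)-4-[(tert-butyldimethylsilyl)oxy]-8a-methyl-1,2,8,8a-tetrahydro-5H-spiro[azulene-3,2'-[1,3]dioxolane]-6-carboxylate | O=C(O[C@@H]1C(=O)OCC1(C)C)C2=CC[C@@]3(C)CCC4(OCCO4)C3=C(O[Si](C)(C)C(C)(C)C)C2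
F9 | step 14 | (3R,3aR,8aS)-3-hydroxy-6,8a-dimethyl-3-(propan-2-yl)-2,3,3a,7,8,8a-hexahydroazulen-4(1H)-one | O=C1C=C(C)CC[C@@]2(C)CC[C@@](O)(C(C)C)[C@H]12
F10 | step 14 | (3R,3aS,4S,8aS)-6,8a-dimethyl-3-(propan-2-yl)-1,2,3,3a,4,7,8,8a-octahydroazulene-3,4-diol | O[C@H]1C=C(C)CC[C@@]2(C)CC[C@@](O)(C(C)C)[C@H]12
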